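**Strategy.** The target is disconnected at the enone level into an (S)-dihydrobenzofuranyl methyl ketone and 2,2-dimethylchroman-6-carbaldehyde. Claisen–Schmidt union and a copper-catalysed enantioselective β-borylation/oxidation of the chalcone then set the carbinol. The chroman's pyran ring (O1, C2, C3, C4, C4a, C8a) is closed last by an acid-catalysed formal (3+3) annulation of 4-hydroxybenzaldehyde with isoprene, which forms C4–C4a and O1–C2 in one operation. It exploits the gem-dimethyl carbon C2 as a tertiary cation bonded to O1, and the C6 formyl group para to O1, which leaves two equivalent ortho sites for C4a. The precursor is just the para-formylphenol and the diene.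

Key step: step 5

Assumption: (R,Sp)-Josiphos is taken, by analogy with simple chalcones, to deliver boron to the enone face that leads to the (S)-carbinol; if a model run showed the opposite sense, the (S,Rp) antipode would be used with nothing else changed.

**Step 1**
Reactants: 1 2,4-dihydroxyacetophenone; 2 2-methylbut-3-en-2-ol
Product: 3 1-[2,4-dihydroxy-5-(3-methylbut-2-en-1-yl)phenyl]ethan-1-one
Conditions: BF3·OEt2 (0.3 equiv), dioxane, rt; chromatography
Reagents that add atoms: none
Why: Friedel–Crafts allylation: BF3 ionises the tertiary allylic alcohol to the 1,1-dimethylallyl cation, which reacts through its primary terminus at C5 (ortho to the 4-OH, para to the 2-OH), the less hindered of the two activated positions, and the C3 isomer is removed by chromatography.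

**Step 2**
Reactants: 3 1-[2,4-dihydroxy-5-(3-methylbut-2-en-1-yl)phenyl]ethan-1-one
Product: 4 1-[2-hydroxy-5-(3-methylbut-2-en-1-yl)-4-(triisopropylsilyloxy)phenyl]ethan-1-one
Conditions: TIPSCl (1.05 equiv), imidazole, DMF, 0 °C
Reagents that add atoms: triisopropylsilyl chloride, CC(C)[Si](Cl)(C(C)C)C(C)C
Why: Chemoselective silyl ether formation: the 2-OH is locked in a hydrogen bond to the acetyl carbonyl and shielded by it, so the bulky silyl chloride should react only at the 4-OH.

**Step 3**
Reactants: 4 1-[2-hydroxy-5-(3-methylbut-2-en-1-yl)-4-(triisopropylsilyloxy)phenyl]ethan-1-one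
Product: 5 1-[5-{[(2R)-3,3-dimethyloxiran-2-yl]methyl}-2-hydroxy-4-(triisopropylsilyloxy)phenyl]ethan-1-one
Conditions: D-fructose-derived Shi ketone (0.3 equiv), Oxone, K2CO3, Bu4NHSO4 (cat.), MeCN–DMM/aq. borate–EDTA buffer (pH 10.5), 0 °C
Reagents that add atoms: Oxone (potassium peroxymonosulfate), [K+].[O-]S(=O)(=O)OO
Why: Shi asymmetric epoxidation: the chiral dioxirane formed in situ transfers oxygen through a spiro transition state to one face of the trisubstituted prenyl olefin, which for the D-fructose-derived ketone should give the (R)-configured epoxide carbon.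

**Step 4**
Reactants: 5 1-[5-{[(2R)-3,3-dimethyloxiran-2-yl]methyl}-2-hydroxy-4-(triisopropylsilyloxy)phenyl]ethan-1-one
Product: 7 1-[(2S)-6-hydroxy-2-(2-hydroxypropan-2-yl)-2,3-dihydro-1-benzofuran-5-yl]ethan-1-one, via desilylated epoxy-phenol 6 (not isolated)
Conditions: TBAF (1.1 equiv), THF, 0 °C → rt; aq. NH4Cl
Reagents that add atoms: none
Why: Fluoride desilylation releases the phenoxide, which opens the epoxide by 5-exo-tet SN2 attack at the secondary carbon with inversion, so the (R)-epoxide carbon becomes (S)-C2 of the dihydrobenzofuran and the tertiary carbon becomes the carbinol.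

**Step 5**
Reactants: 8 4-hydroxybenzaldehyde; 9 isoprene
Product: 11 2,2-dimethyl-3,4-dihydro-2H-chromene-6-carbaldehyde, via ortho-prenylphenol 10 (not isolated)
Conditions: isoprene (1.5 equiv, slow addition), 85% H3PO4, xylene, 35 °C → 70 °C
Reagents that add atoms: none
Why: Phosphoric acid protonates isoprene to the 1,1-dimethylallyl cation, which alkylates the phenol through its primary terminus ortho to the hydroxyl (directly or by O-prenylation and acid-promoted 1,3-shift) to give 10, whose trisubstituted alkene is then protonated to the tertiary cation at the future C2 and trapped by the phenolic oxygen. The closest known reaction type is the acid-catalysed chroman annulation of phenols with isoprene (Friedel–Crafts prenylation followed by hydroalkoxylation), a reaction type that extends to hydroxyaryl aldehydes and ketones. The pyran ring closes by 6-endo-trig Markovnikov attack of O1 on C2, the 5-exo alternative being excluded because it would need a secondary cation at C3. No stereocentre is created. The step needs C-alkylation ortho to the hydroxyl, a single prenyl unit and ring closure without attack on the aldehyde: the formyl group blocks the para position and directs meta to itself, which is the same carbon as ortho to OH, the two ortho sites are equivalent by symmetry, and slow addition of the diene limits both a second prenylation and its oligomerisation.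

**Step 6**
Reactants: 7 1-[(2S)-6-hydroxy-2-(2-hydroxypropan-2-yl)-2,3-dihydro-1-benzofuran-5-yl]ethan-1-one; 11 2,2-dimethyl-3,4-dihydro-2H-chromene-6-carbaldehyde
Product: 13 (2E)-3-(2,2-dimethyl-3,4-dihydro-2H-chromen-6-yl)-1-[(2S)-6-hydroxy-2-(2-hydroxypropan-2-yl)-2,3-dihydro-1-benzofuran-5-yl]prop-2-en-1-one, via epimeric aldol adduct 12 (not isolated)
Conditions: KOH (5 equiv, 50% aq.), EtOH, rt, 48 h; 1 M HCl to pH 5, 0 °C
Reagents that add atoms: none
Why: Claisen–Schmidt condensation: the enolate of the ortho-hydroxyaryl methyl ketone adds to the non-enolisable aldehyde and E1cB dehydration should give the conjugated (E)-enone, while the 2'-phenoxide is a poor oxa-Michael donor under these conditions and the dihydrofuran stereocentre carries no acidic hydrogen.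

**Step 7**
Reactants: 13 (2E)-3-(2,2-dimethyl-3,4-dihydro-2H-chromen-6-yl)-1-[(2S)-6-hydroxy-2-(2-hydroxypropan-2-yl)-2,3-dihydro-1-benzofuran-5-yl]prop-2-en-1-one
Product: 15 (3S)-3-(2,2-dimethyl-3,4-dihydro-2H-chromen-6-yl)-3-hydroxy-1-[(2S)-6-hydroxy-2-(2-hydroxypropan-2-yl)-2,3-dihydro-1-benzofuran-5-yl]propan-1-one, via beta-boryl ketone 14 (not isolated)
Conditions: CuCl (5 mol %), NaOtBu (10 mol %), (R,Sp)-Josiphos (5.5 mol %), B2pin2 (1.2 equiv), MeOH (2 equiv), THF, rt; then NaBO3·4H2O (3 equiv), THF/H2O, 0 °C → rt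
Reagents that add atoms: bis(pinacolato)diboron (boryl group of 14), CC1(C)OB(OC1(C)C)B1OC(C)(C)C(C)(C)O1; sodium perborate (carbinol oxygen of 15), [Na+].[Na+].O[B-]1(O)OO[B-](O)(O)OO1
Why: Copper-catalysed enantioselective conjugate borylation: the chiral bisphosphine–Cu–Bpin species adds to one face of the (E)-enone under ligand control, methanol protonates the copper enolate, and perborate oxidation of the C–B bond with retention should give the (S)-carbinol, the remote dihydrofuran stereocentre having no influence and any minor diastereomer being separable.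

**Compound list**
1 | 2,4-dihydroxyacetophenone | CC(=O)c1ccc(O)cc1O | starting material
2 | 2-methylbut-3-en-2-ol | CC(C)(O)C=C | starting material
3 | 1-[2,4-dihydroxy-5-(3-methylbut-2-en-1-yl)phenyl]ethan-1-one | CC(=O)c1cc(CC=C(C)C)c(O)cc1O | intermediate
4 | 1-[2-hydroxy-5-(3-methylbut-2-en-1-yl)-4-(triisopropylsilyloxy)phenyl]ethan-1-one | CC(=O)c1cc(CC=C(C)C)c(O[Si](C(C)C)(C(C)C)C(C)C)cc1O | intermediate
5 | 1-[5-{[(2R)-3,3-dimethyloxiran-2-yl]methyl}-2-hydroxy-4-(triisopropylsilyloxy)phenyl]ethan-1-one | CC(=O)c1cc(C[C@H]2OC2(C)C)c(O[Si](C(C)C)(C(C)C)C(C)C)cc1O | intermediate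
6 | 1-[5-{[(2R)-3,3-dimethyloxiran-2-yl]methyl}-2,4-dihydroxyphenyl]ethan-1-one | CC(=O)c1cc(C[C@H]2OC2(C)C)c(O)cc1O | intermediate (not isolated)
7 | 1-[(2S)-6-hydroxy-2-(2-hydroxypropan-2-yl)-2,3-dihydro-1-benzofuran-5-yl]ethan-1-one | CC(=O)c1cc2c(cc1O)O[C@H](C(C)(C)O)C2 | intermediate
8 | 4-hydroxybenzaldehyde | O=Cc1ccc(O)cc1 | starting material
9 | isoprene (2-methylbuta-1,3-diene) | C=CC(C)=C | starting material
10 | 4-hydroxy-3-(3-methylbut-2-en-1-yl)benzaldehyde | CC(C)=CCc1cc(C=O)ccc1O | intermediate (not isolated)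
11 | 2,2-dimethyl-3,4-dihydro-2H-chromene-6-carbaldehyde | CC1(C)CCc2cc(C=O)ccc2O1 | intermediate
12 | (3RS)-3-(2,2-dimethyl-3,4-dihydro-2H-chromen-6-yl)-3-hydroxy-1-[(2S)-6-hydroxy-2-(2-hydroxypropan-2-yl)-2,3-dihydro-1-benzofuran-5-yl]propan-1-one (both carbinol epimers) | CC1(C)CCc2cc(C(O)CC(=O)c3cc4c(cc3O)O[C@H](C(C)(C)O)C4)ccc2O1 | intermediate (not isolated)
13 | (2E)-3-(2,2-dimethyl-3,4-dihydro-2H-chromen-6-yl)-1-[(2S)-6-hydroxy-2-(2-hydroxypropan-2-yl)-2,3-dihydro-1-benzofuran-5-yl]prop-2-en-1-one | CC1(C)CCc2cc(/C=C/C(=O)c3cc4c(cc3O)O[C@H](C(C)(C)O)C4)ccc2O1 | intermediate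
14 | (3S)-3-(2,2-dimethyl-3,4-dihydro-2H-chromen-6-yl)-1-[(2S)-6-hydroxy-2-(2-hydroxypropan-2-yl)-2,3-dihydro-1-benzofuran-5-yl]-3-(4,4,5,5-tetramethyl-1,3,2-dioxaborolan-2-yl)propan-1-one | CC1(C)CCc2cc([C@@H](B5OC(C)(C)C(C)(C)O5)CC(=O)c3cc4c(cc3O)O[C@H](C(C)(C)O)C4)ccc2O1 | intermediate (not isolated)
15 | (3S)-3-(2,2-dimethyl-3,4-dihydro-2H-chromen-6-yl)-3-hydroxy-1-[(2S)-6-hydroxy-2-(2-hydroxypropan-2-yl)-2,3-dihydro-1-benzofuran-5-yl]propan-1-one | CC1(C)CCc2cc([C@@H](O)CC(=O)c3cc4c(cc3O)O[C@H](C(C)(C)O)C4)ccc2O1 | target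

**Step count.** Total: 7 steps. Longest linear sequence: 6 steps (1, 2, 3, 4, 6, 7); step 5 is a one-step branch that joins at step 6.

**Steps most likely to fail**

Step 5 (key step). The formyl-deactivated phenol may be alkylated more slowly than isoprene oligomerises, and uncyclised or doubly prenylated phenols or Prins-type attack on the aldehyde may compete. The fallback sets out from 8 and closes the same ring by a pericyclic cascade. O-Alkylation of 8 with 3-chloro-3-methylbut-1-yne (K2CO3, KI, CuI cat., acetone, reflux) should give 4-[(2-methylbut-3-yn-2-yl)oxy]benzaldehyde F1. Heating in N,N-diethylaniline at about 190 °C should trigger propargyl Claisen rearrangement, 1,5-hydrogen shift and oxa-6π electrocyclisation to 2,2-dimethyl-2H-chromene-6-carbaldehyde F2. Chemoselective hydrogenation of the C3=C4 bond (H2, Pd/C poisoned with Ph2S, EtOAc) then returns to the route at 11.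

Step 7. The free, chelating 2'-phenol may sequester copper or add to the enone (flavanone formation), eroding conversion and face selectivity. The basic peroxide oxidation may also cause retro-aldol cleavage, dehydration or aryl-ketone oxidation. The fallback sets out from 7 and 11 and forms the C–C bond and the stereocentre together. Silylation of 7 (TMSOTf, Et3N, CH2Cl2, 0 °C) should give 2-{(2S)-6-(trimethylsilyloxy)-5-[1-(trimethylsilyloxy)ethenyl]-2,3-dihydro-1-benzofuran-2-yl}-2-(trimethylsilyloxy)propane F3. A Lewis-base-catalysed Mukaiyama aldol addition of F3 to 11 follows (SiCl4, the chiral bisphosphoramide enantiomer that exposes the Si face of the aldehyde, CH2Cl2, −78 °C; aq. NaHCO3/KF work-up). It should give the bis(trimethylsilyl) ether of the target, (3S)-3-(2,2-dimethyl-3,4-dihydro-2H-chromen-6-yl)-3-hydroxy-1-{(2S)-6-(trimethylsilyloxy)-2-[2-(trimethylsilyloxy)propan-2-yl]-2,3-dihydro-1-benzofuran-5-yl}propan-1-one F4. Citric acid in methanol removes the silyl groups and returns to the route at 15.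

Step 1. Alkylation may be poorly regioselective (C3 against C5, O-alkylation, acid cyclisation to chromans) and may run on to dialkylation. The fallback sets out from 1 and fixes the position by halogenation. Iodination with ICl in acetic acid should give 1-(2,4-dihydroxy-5-iodophenyl)ethan-1-one F5. Stille coupling with tributyl(3-methylbut-2-en-1-yl)stannane (Pd(PPh3)4, DMF, 90 °C) then returns to the route at 3.

**Further compounds**
F1 | step 5 | 4-[(2-methylbut-3-yn-2-yl)oxy]benzaldehyde | CC(C)(C#C)Oc1ccc(C=O)cc1
F2 | step 5 | 2,2-dimethyl-2H-chromene-6-carbaldehyde | CC1(C)C=Cc2cc(C=O)ccc2O1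
F3 | step 7 | 2-{(2S)-6-(trimethylsilyloxy)-5-[1-(trimethylsilyloxy)ethenyl]-2,3-dihydro-1-benzofuran-2-yl}-2-(trimethylsilyloxy)propane | C=C(O[Si](C)(C)C)c1cc2c(cc1O[Si](C)(C)C)O[C@H](C(C)(C)O[Si](C)(C)C)C2
F4 | step 7 | (3S)-3-(2,2-dimethyl-3,4-dihydro-2H-chromen-6-yl)-3-hydroxy-1-{(2S)-6-(trimethylsilyloxy)-2-[2-(trimethylsilyloxy)propan-2-yl]-2,3-dihydro-1-benzofuran-5-yl}propan-1-one | CC1(C)CCc2cc([C@@H](O)CC(=O)c3cc4c(cc3O[Si](C)(C)C)O[C@H](C(C)(C)O[Si](C)(C)C)C4)ccc2O1
F5 | step 1 | 1-(2,4-dihydroxy-5-iodophenyl)ethan-1-one | CC(=O)c1cc(I)c(O)cc1O
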